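Counting the skeleton from the ester carbon (C1), the molecule is divided between C10, the methyl-bearing olefinic carbon of the side chain, and C11, the first CH2 of the ethylene link to the cyclohexenone ring. C11 lies δ to the ring carbonyl C15 through C12 and the C13=C14 bond, so it is the terminus of a 2,4-dienone acceptor. The key step unites a dioxane ester carrying a methyl alkyne with 3-ethenyl-2,4,4-trimethylcyclohex-2-enone: syn-hydrozirconation and copper-catalysed 1,6-addition form C10–C11, the E-trisubstituted alkene and, after γ-protonation, the ring enone in one operation. The dioxane arises from (R)-linalool by oxetane perhydrolysis, anti-crotylation and SN2 peroxide closure.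

Key step: step 14

Remark: (R)-(−)-linalool of high enantiomeric purity is assumed; the O–O bond is installed early, so every later step of the main route avoids free phosphines, aluminium and boron hydride reductants and strong amine bases.

Step 1
Reactants: 1 (R)-linalool [(3R)-3,7-dimethylocta-1,6-dien-3-ol]
Product: 3 (3R)-3,7-dimethyloct-6-ene-1,3-diol, via alkylborane 2 (not isolated)
Conditions: 9-BBN, THF, 0 °C → rt; then NaOH, H2O2, 0 °C
Reagents that add atoms: hydrogen peroxide, OO
Why: Anti-Markovnikov hydroboration–oxidation, in which the bulky borane adds only to the monosubstituted vinyl group and leaves the trisubstituted alkene and the carbinol stereocentre of linalool untouched.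

Step 2
Reactants: 3 (3R)-3,7-dimethyloct-6-ene-1,3-diol
Product: 5 (2R)-2-methyl-2-(4-methylpent-3-en-1-yl)oxetane, via tosylate 4 (not isolated)
Conditions: n-BuLi (1 equiv), THF, 0 °C; TsCl; n-BuLi (1 equiv), 0 → 60 °C
Reagents that add atoms: none
Why: One-pot monotosylation of the primary alkoxide and intramolecular Williamson etherification (4-exo-tet) by the tertiary alkoxide, which keeps the C–O bond at the stereocentre and so retains its configuration.

Step 3
Reactants: 5 (2R)-2-methyl-2-(4-methylpent-3-en-1-yl)oxetane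
Product: 7 3-[(2R)-2-methyloxetan-2-yl]propanal, via ozonide 6 (not isolated)
Conditions: O3, CH2Cl2, −78 °C; then Me2S, −78 °C → rt
Reagents that add atoms: ozone, [O-][O+]=O
Why: Ozonolysis with reductive work-up cleaves the only C=C bond, releasing acetone and leaving the two methylene groups of the homoprenyl chain between the new aldehyde and the oxetane, whose ring and stereocentre are inert.

Step 4
Reactants: 7 3-[(2R)-2-methyloxetan-2-yl]propanal
Product: 9 (3S,4R)-3-methyl-6-[(2R)-2-methyloxetan-2-yl]hex-1-en-4-ol, via borinate 8 (not isolated)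
Conditions: (E)-but-2-ene, KOtBu, n-BuLi, THF, −45 °C; (−)-Ipc2BOMe, −78 °C; BF3·OEt2; then 7, −78 °C; NaOH, H2O2
Reagents that add atoms: (E)-but-2-ene, C/C=C/C, delivered as (E)-crotyldiisopinocampheylborane, C/C=C/CB([C@@H]1C[C@@H]2C[C@H]([C@H]1C)C2(C)C)[C@@H]1C[C@@H]2C[C@H]([C@H]1C)C2(C)C
Why: Brown crotylation, in which the (E)-crotylborane reacts through a closed chair transition state to give the 3,4-anti relationship and the isopinocampheyl groups derived from (+)-α-pinene direct the transfer to the Si face of the aldehyde, setting both new stereocentres as (3S,4R).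

Step 5
Reactants: 9 (3S,4R)-3-methyl-6-[(2R)-2-methyloxetan-2-yl]hex-1-en-4-ol
Product: 10 (3S,4R)-3-methyl-6-[(2R)-2-methyloxetan-2-yl]hex-1-en-4-yl methanesulfonate
Conditions: MsCl, Et3N, CH2Cl2, 0 °C
Reagents that add atoms: methanesulfonyl chloride, CS(=O)(=O)Cl
Why: Sulfonylation of the secondary alcohol occurs at oxygen with retention and turns the carbinol carbon into the electrophile for the later peroxide ring closure.

Step 6
Reactants: 10 (3S,4R)-3-methyl-6-[(2R)-2-methyloxetan-2-yl]hex-1-en-4-yl methanesulfonate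
Product: 11 (3S,4R,7S)-7-hydroperoxy-9-hydroxy-3,7-dimethylnon-1-en-4-yl methanesulfonate
Conditions: H2O2 (anhydrous, in Et2O), TMSOTf (cat.), Et2O, −78 → 0 °C
Reagents that add atoms: hydrogen peroxide, OO
Why: Lewis-acid-promoted perhydrolysis of a 2,2-disubstituted oxetane, in which H2O2 attacks the activated ring at the tertiary carbon in an SN2-like manner with inversion, so that all atoms of 10 are kept, the ring CH2CH2O arm becomes the 2-hydroxyethyl group and the peroxide-bearing quaternary centre is set as (7S).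

Step 7
Reactants: 11 (3S,4R,7S)-7-hydroperoxy-9-hydroxy-3,7-dimethylnon-1-en-4-yl methanesulfonate
Product: 12 2-[(3S,6S)-6-[(2S)-but-3-en-2-yl]-3-methyl-1,2-dioxan-3-yl]ethan-1-ol
Conditions: KOtBu (1.05 equiv), 18-crown-6, THF, 0 °C → rt
Reagents that add atoms: none
Why: Intramolecular SN2 alkylation of the selectively deprotonated hydroperoxide (6-exo-tet) on the secondary mesylate closes the 1,2-dioxane with inversion at the carbinol carbon, which gives the ring CH centre its required configuration.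

Step 8
Reactants: 12 2-[(3S,6S)-6-[(2S)-but-3-en-2-yl]-3-methyl-1,2-dioxan-3-yl]ethan-1-ol
Product: 14 (3R,6S)-6-[(2S)-but-3-en-2-yl]-3-methyl-3-(pent-3-yn-1-yl)-1,2-dioxane, via triflate 13 (not isolated)
Conditions: Tf2O, 2,6-lutidine, CH2Cl2, −78 °C; then 1-propynyllithium, THF/DMPU, −78 → −20 °C
Reagents that add atoms: 1-propynyllithium, [Li]C#CC
Why: SN2 alkylation of a lithium acetylide by a primary triflate is fast at low temperature and the weakly reducing sp-carbanion should spare the dialkyl peroxide, so the side arm gains the three carbons of the methyl alkyne without touching a stereocentre.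

Step 9
Reactants: 14 (3R,6S)-6-[(2S)-but-3-en-2-yl]-3-methyl-3-(pent-3-yn-1-yl)-1,2-dioxane
Product: 17 (2R)-2-[(3S,6R)-6-methyl-6-(pent-3-yn-1-yl)-1,2-dioxan-3-yl]propanoic acid, via ozonide 15 (not isolated), via aldehyde 16 (not isolated)
Conditions: O3 (1 equiv), CH2Cl2, −78 °C; Me2S; then NaClO2, NaH2PO4, 2-methylbut-2-ene, t-BuOH/H2O, 0 °C
Reagents that add atoms: ozone, [O-][O+]=O; sodium chlorite, [Na+].[O-]Cl=O
Why: Ozonolysis discriminates the terminal alkene from the much less reactive internal alkyne and the buffered Pinnick oxidation converts the α-branched β-peroxy aldehyde at once into the acid, so that C2 should not epimerise and the peroxide should not be eliminated.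

Step 10
Reactants: 17 (2R)-2-[(3S,6R)-6-methyl-6-(pent-3-yn-1-yl)-1,2-dioxan-3-yl]propanoic acid
Product: 18 methyl (2R)-2-[(3S,6R)-6-methyl-6-(pent-3-yn-1-yl)-1,2-dioxan-3-yl]propanoate
Conditions: TMSCHN2, MeOH/toluene, 0 °C
Reagents that add atoms: trimethylsilyldiazomethane, C[Si](C)(C)C=[N+]=[N-]
Why: Esterification with the diazoalkane is neutral and therefore avoids base-induced β-elimination of the peroxide from the ester.

Step 11
Reactants: 19 2-methylcyclohexane-1,3-dione
Product: 20 2-methyl-3-(2-methylpropoxy)cyclohex-2-en-1-one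
Conditions: 2-methylpropan-1-ol, p-TsOH (cat.), toluene, reflux (Dean–Stark)
Reagents that add atoms: 2-methylpropan-1-ol, CC(C)CO
Why: Acid-catalysed enol etherification of the cyclic 1,3-dione, driven by azeotropic removal of water, gives the vinylogous ester.

Step 12
Reactants: 20 2-methyl-3-(2-methylpropoxy)cyclohex-2-en-1-one
Product: 22 2,6,6-trimethyl-3-(2-methylpropoxy)cyclohex-2-en-1-one, via monomethyl enone 21 (not isolated)
Conditions: LDA, THF, −78 °C; MeI; then LDA, −78 °C; MeI, −78 → 0 °C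
Reagents that add atoms: iodomethane, CI
Why: Kinetic deprotonation of a vinylogous ester occurs at the α′-carbon, so two successive enolate alkylations build the gem-dimethyl group there.

Step 13
Reactants: 22 2,6,6-trimethyl-3-(2-methylpropoxy)cyclohex-2-en-1-one
Product: 24 3-ethenyl-2,4,4-trimethylcyclohex-2-en-1-one, via carbinol 23 (not isolated)
Conditions: vinylmagnesium bromide, CeCl3, THF, −78 → 0 °C; then 1 M HCl, rt
Reagents that add atoms: vinylmagnesium bromide, C=C[Mg]Br
Why: Stork–Danheiser transposition, in which 1,2-addition of the vinyl nucleophile to the hindered carbonyl is followed by acid hydrolysis of the enol ether and dehydration to the transposed dienone.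

Step 14
Reactants: 18 methyl (2R)-2-[(3S,6R)-6-methyl-6-(pent-3-yn-1-yl)-1,2-dioxan-3-yl]propanoate and 24 3-ethenyl-2,4,4-trimethylcyclohex-2-en-1-one
Product: 27 methyl (2R)-2-[(3S,6R)-6-methyl-6-[(3E)-4-methyl-6-(2,6,6-trimethyl-3-oxocyclohex-1-en-1-yl)hex-3-en-1-yl]-1,2-dioxan-3-yl]propanoate, via alkenylzirconocene 25 (not isolated), via silyl dienol ether 26 (not isolated)
Conditions: Cp2Zr(H)Cl (1.3 equiv), THF, rt; then 24, CuI·0.75SMe2 (10 mol %), TMSCl, THF, 0 → 40 °C; then 1 M HCl, THF, 0 °C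
Reagents that add atoms: none
Why: Proposed new method: Cp2Zr(H)Cl adds syn across the methyl alkyne of 18 and, under equilibrating conditions, places zirconium on the less hindered methyl-bearing carbon C10 to give the (E)-alkenylzirconocene 25; transmetalation to catalytic monovalent copper and TMSCl-assisted 1,6-addition to dienone 24 forms the C10–C11 bond at the unsubstituted δ-CH2, and the silyl dienol ether 26 is hydrolysed with γ-protonation to the conjugated, tetrasubstituted ring enone. The closest known reaction types are the copper-catalysed 1,4-addition of alkenylzirconocenes to enones and the 1,6-addition of alkenylcopper reagents to 2,4-dienoates and dienones; their combination on a 3-vinylcyclohexenone is what is new. No ring is closed and no stereocentre is created; the E geometry follows from syn-hydrometalation and retentive alkenyl transfer, and both geometrical isomers of the exocyclic dienol ether should converge on the same enone. The step needs 1,6- over 1,4- and 1,2-addition, which the fully substituted β-carbon C13, flanked by the gem-dimethyl carbon and the C14 methyl group, should enforce, and it needs zirconium at C10 and not at C9, which the size difference between CH3 and CH2R should secure. It also needs the O–O bond and the methyl ester to survive, which rests on the low reactivity of Cp2Zr(H)Cl toward hindered dialkyl peroxides and esters at room temperature and on the absence of organolithium or Grignard reagents.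

Compound list
1 | (R)-linalool, (3R)-3,7-dimethylocta-1,6-dien-3-ol | C=C[C@](C)(O)CCC=C(C)C | starting material
2 | (3S)-1-(9-borabicyclo[3.3.1]nonan-9-yl)-3,7-dimethyloct-6-en-3-ol | C1CC2CCCC(C1)B2CC[C@](C)(O)CCC=C(C)C | intermediate
3 | (3R)-3,7-dimethyloct-6-ene-1,3-diol | OCC[C@](C)(O)CCC=C(C)C | intermediate
4 | (3R)-3-hydroxy-3,7-dimethyloct-6-en-1-yl 4-methylbenzenesulfonate | Cc1ccc(cc1)S(=O)(=O)OCC[C@](C)(O)CCC=C(C)C | intermediate
5 | (2R)-2-methyl-2-(4-methylpent-3-en-1-yl)oxetane | CC(C)=CCC[C@]1(C)CCO1 | intermediate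
6 | 3,3-dimethyl-5-{2-[(2R)-2-methyloxetan-2-yl]ethyl}-1,2,4-trioxolane (epimers at the ozonide CH) | CC1(C)OOC(CC[C@]2(C)CCO2)O1 | intermediate
7 | 3-[(2R)-2-methyloxetan-2-yl]propanal | O=CCC[C@]1(C)CCO1 | intermediate
8 | (3S,4R)-3-methyl-6-[(2R)-2-methyloxetan-2-yl]hex-1-en-4-yl diisopinocampheylborinate | C=C[C@H](C)[C@H](OB([C@@H]1C[C@@H]2C[C@H]([C@H]1C)C2(C)C)[C@@H]1C[C@@H]2C[C@H]([C@H]1C)C2(C)C)CC[C@]1(C)CCO1 | intermediate
9 | (3S,4R)-3-methyl-6-[(2R)-2-methyloxetan-2-yl]hex-1-en-4-ol | C=C[C@H](C)[C@H](O)CC[C@]1(C)CCO1 | intermediate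
10 | (3S,4R)-3-methyl-6-[(2R)-2-methyloxetan-2-yl]hex-1-en-4-yl methanesulfonate | C=C[C@H](C)[C@H](OS(C)(=O)=O)CC[C@]1(C)CCO1 | intermediate
11 | (3S,4R,7S)-7-hydroperoxy-9-hydroxy-3,7-dimethylnon-1-en-4-yl methanesulfonate | C=C[C@H](C)[C@H](OS(C)(=O)=O)CC[C@@](C)(CCO)OO | intermediate
12 | 2-[(3S,6S)-6-[(2S)-but-3-en-2-yl]-3-methyl-1,2-dioxan-3-yl]ethan-1-ol | C=C[C@H](C)[C@@H]1CC[C@@](C)(CCO)OO1 | intermediate
13 | 2-[(3S,6S)-6-[(2S)-but-3-en-2-yl]-3-methyl-1,2-dioxan-3-yl]ethyl trifluoromethanesulfonate | C=C[C@H](C)[C@@H]1CC[C@@](C)(CCOS(=O)(=O)C(F)(F)F)OO1 | intermediate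
14 | (3R,6S)-6-[(2S)-but-3-en-2-yl]-3-methyl-3-(pent-3-yn-1-yl)-1,2-dioxane | C=C[C@H](C)[C@@H]1CC[C@@](C)(CCC#CC)OO1 | intermediate
15 | (3R,6S)-3-methyl-3-(pent-3-yn-1-yl)-6-[(1R)-1-(1,2,4-trioxolan-3-yl)ethyl]-1,2-dioxane (epimers at the ozonide CH) | C1OOC(O1)[C@H](C)[C@@H]2CC[C@@](C)(CCC#CC)OO2 | intermediate
16 | (2R)-2-[(3S,6R)-6-methyl-6-(pent-3-yn-1-yl)-1,2-dioxan-3-yl]propanal | O=C[C@H](C)[C@@H]1CC[C@@](C)(CCC#CC)OO1 | intermediate
17 | (2R)-2-[(3S,6R)-6-methyl-6-(pent-3-yn-1-yl)-1,2-dioxan-3-yl]propanoic acid | OC(=O)[C@H](C)[C@@H]1CC[C@@](C)(CCC#CC)OO1 | intermediate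
18 | methyl (2R)-2-[(3S,6R)-6-methyl-6-(pent-3-yn-1-yl)-1,2-dioxan-3-yl]propanoate | COC(=O)[C@H](C)[C@@H]1CC[C@@](C)(CCC#CC)OO1 | intermediate
19 | 2-methylcyclohexane-1,3-dione | CC1C(=O)CCCC1=O | starting material
20 | 2-methyl-3-(2-methylpropoxy)cyclohex-2-en-1-one | CC1=C(OCC(C)C)CCCC1=O | intermediate
21 | 2,6-dimethyl-3-(2-methylpropoxy)cyclohex-2-en-1-one (racemic) | CC1CCC(OCC(C)C)=C(C)C1=O | intermediate
22 | 2,6,6-trimethyl-3-(2-methylpropoxy)cyclohex-2-en-1-one | CC1=C(OCC(C)C)CCC(C)(C)C1=O | intermediate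
23 | 1-ethenyl-2,6,6-trimethyl-3-(2-methylpropoxy)cyclohex-2-en-1-ol (racemic) | C=CC1(O)C(C)=C(OCC(C)C)CCC1(C)C | intermediate
24 | 3-ethenyl-2,4,4-trimethylcyclohex-2-en-1-one | C=CC1=C(C)C(=O)CCC1(C)C | intermediate
25 | methyl (2R)-2-[(3S,6R)-6-{(3E)-4-[chlorobis(η5-cyclopentadienyl)zirconio]pent-3-en-1-yl}-6-methyl-1,2-dioxan-3-yl]propanoate | COC(=O)[C@H](C)[C@@H]1CC[C@@](C)(CC/C=C(\C)[Zr](Cl)(C2C=CC=C2)C2C=CC=C2)OO1 | intermediate
26 | methyl (2R)-2-[(3S,6R)-6-methyl-6-[(3E)-4-methyl-6-{2,6,6-trimethyl-3-[(trimethylsilyl)oxy]cyclohex-2-en-1-ylidene}hex-3-en-1-yl]-1,2-dioxan-3-yl]propanoate (both geometries at the exocyclic C=C) | COC(=O)[C@H](C)[C@@H]1CC[C@@](C)(CC/C=C(\C)CC=C2C(C)=C(O[Si](C)(C)C)CCC2(C)C)OO1 | intermediate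
27 | methyl (2R)-2-[(3S,6R)-6-methyl-6-[(3E)-4-methyl-6-(2,6,6-trimethyl-3-oxocyclohex-1-en-1-yl)hex-3-en-1-yl]-1,2-dioxan-3-yl]propanoate | COC(=O)[C@H](C)[C@@H]1CC[C@@](C)(CC/C=C(\C)CCC2=C(C)C(=O)CCC2(C)C)OO1 | target

Total step count: 14. Longest linear sequence: 11 steps (steps 1 to 10, then step 14).

Steps most likely to fail

Step 14. The alkenyl group may fail to transfer from copper to the twisted, hindered dienone, so that protonation of the alkenylmetal or 1,2-addition takes over, and monovalent copper may cleave the O–O bond by single-electron transfer. The fallback sets out from 18 and 24 and comes back at 27; it replaces the conjugate addition by a palladium-catalysed B-alkyl Suzuki–Miyaura coupling that needs no copper and no enone acceptor. Alkyne 18 would be hydrozirconated as in step 14 and the alkenylzirconocene quenched with I2 to give methyl (2R)-2-[(3S,6R)-6-[(3E)-4-iodopent-3-en-1-yl]-6-methyl-1,2-dioxan-3-yl]propanoate F1. Dienone 24 would be reduced under Luche conditions (NaBH4, CeCl3·7H2O, MeOH, 0 °C) to racemic 3-ethenyl-2,4,4-trimethylcyclohex-2-en-1-ol F2, silylated (TBSCl, imidazole, DMF) to tert-butyl[(3-ethenyl-2,4,4-trimethylcyclohex-2-en-1-yl)oxy]dimethylsilane F3 and hydroborated at the vinyl group with 9-BBN to 9-[2-(3-{[tert-butyl(dimethyl)silyl]oxy}-2,6,6-trimethylcyclohex-1-en-1-yl)ethyl]-9-borabicyclo[3.3.1]nonane F4. Coupling of F4 with F1 (PdCl2(dppf), AsPh3, Cs2CO3, DMF/THF/H2O, rt) should give methyl (2R)-2-[(3S,6R)-6-[(3E)-6-(3-{[tert-butyl(dimethyl)silyl]oxy}-2,6,6-trimethylcyclohex-1-en-1-yl)-4-methylhex-3-en-1-yl]-6-methyl-1,2-dioxan-3-yl]propanoate F5 as a pair of carbinol epimers. HF·pyridine should then release methyl (2R)-2-[(3S,6R)-6-[(3E)-6-(3-hydroxy-2,6,6-trimethylcyclohex-1-en-1-yl)-4-methylhex-3-en-1-yl]-6-methyl-1,2-dioxan-3-yl]propanoate F6, and MnO2 (or Dess–Martin periodinane) should oxidise both epimers of this allylic alcohol to 27.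

Step 7. E2 elimination of the β-branched homoallylic mesylate to a conjugated diene may outrun the 6-exo-tet attack of the peroxide anion. The fallback sets out from aldehyde 7 and comes back at 18; it gives up the stereospecific SN2 closure for an oxa-Michael closure. Wittig reaction of 7 with methyl 2-(triphenylphosphoranylidene)propanoate would give methyl (2E)-2-methyl-5-[(2R)-2-methyloxetan-2-yl]pent-2-enoate F7, and perhydrolysis as in step 6 would give methyl (2E,6S)-6-hydroperoxy-8-hydroxy-2,6-dimethyloct-2-enoate F8. Et2NH in CF3CH2OH should bring about intramolecular conjugate addition of the hydroperoxide (6-exo-trig), and chromatographic separation from the C2/C3 diastereomers should give methyl (2R)-2-[(3S,6S)-6-(2-hydroxyethyl)-6-methyl-1,2-dioxan-3-yl]propanoate F9. Tf2O and 2,6-lutidine would convert it into methyl (2R)-2-[(3S,6S)-6-methyl-6-{2-[(trifluoromethanesulfonyl)oxy]ethyl}-1,2-dioxan-3-yl]propanoate F10, and 1-propynyllithium at −78 °C should then give 18.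

Step 8. The acetylide may attack the O–O bond, by nucleophilic or single-electron pathways, or eliminate the triflate instead of substituting it. The fallback sets out from triflate 13 and comes back at 14; it replaces the organolithium by a catalytic copper acetylide. Bu4NI would convert 13 into (3S,6S)-6-[(2S)-but-3-en-2-yl]-3-(2-iodoethyl)-3-methyl-1,2-dioxane F11, which would be coupled with propyne in an alkyl Sonogashira reaction ([Pd(allyl)Cl]2, 1,3-bis(1-adamantyl)imidazolium chloride, CuI, Cs2CO3, DMF/Et2O, 45 °C) to give 14.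

Further compounds
F1 | step 14 | methyl (2R)-2-[(3S,6R)-6-[(3E)-4-iodopent-3-en-1-yl]-6-methyl-1,2-dioxan-3-yl]propanoate | COC(=O)[C@H](C)[C@@H]1CC[C@@](C)(CC/C=C(\C)I)OO1
F2 | step 14 | 3-ethenyl-2,4,4-trimethylcyclohex-2-en-1-ol (racemic) | C=CC1=C(C)C(O)CCC1(C)C
F3 | step 14 | tert-butyl[(3-ethenyl-2,4,4-trimethylcyclohex-2-en-1-yl)oxy]dimethylsilane (racemic) | C=CC1=C(C)C(O[Si](C)(C)C(C)(C)C)CCC1(C)C
F4 | step 14 | 9-[2-(3-{[tert-butyl(dimethyl)silyl]oxy}-2,6,6-trimethylcyclohex-1-en-1-yl)ethyl]-9-borabicyclo[3.3.1]nonane | C1CC2CCCC(C1)B2CCC1=C(C)C(O[Si](C)(C)C(C)(C)C)CCC1(C)C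
F5 | step 14 | methyl (2R)-2-[(3S,6R)-6-[(3E)-6-(3-{[tert-butyl(dimethyl)silyl]oxy}-2,6,6-trimethylcyclohex-1-en-1-yl)-4-methylhex-3-en-1-yl]-6-methyl-1,2-dioxan-3-yl]propanoate (carbinol epimers) | COC(=O)[C@H](C)[C@@H]1CC[C@@](C)(CC/C=C(\C)CCC2=C(C)C(O[Si](C)(C)C(C)(C)C)CCC2(C)C)OO1
F6 | step 14 | methyl (2R)-2-[(3S,6R)-6-[(3E)-6-(3-hydroxy-2,6,6-trimethylcyclohex-1-en-1-yl)-4-methylhex-3-en-1-yl]-6-methyl-1,2-dioxan-3-yl]propanoate (carbinol epimers) | COC(=O)[C@H](C)[C@@H]1CC[C@@](C)(CC/C=C(\C)CCC2=C(C)C(O)CCC2(C)C)OO1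
F7 | step 7 | methyl (2E)-2-methyl-5-[(2R)-2-methyloxetan-2-yl]pent-2-enoate | COC(=O)/C(C)=C/CC[C@]1(C)CCO1
F8 | step 7 | methyl (2E,6S)-6-hydroperoxy-8-hydroxy-2,6-dimethyloct-2-enoate | COC(=O)/C(C)=C/CC[C@@](C)(CCO)OO
F9 | step 7 | methyl (2R)-2-[(3S,6S)-6-(2-hydroxyethyl)-6-methyl-1,2-dioxan-3-yl]propanoate | COC(=O)[C@H](C)[C@@H]1CC[C@@](C)(CCO)OO1
F10 | step 7 | methyl (2R)-2-[(3S,6S)-6-methyl-6-{2-[(trifluoromethanesulfonyl)oxy]ethyl}-1,2-dioxan-3-yl]propanoate | COC(=O)[C@H](C)[C@@H]1CC[C@@](C)(CCOS(=O)(=O)C(F)(F)F)OO1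
F11 | step 8 | (3S,6S)-6-[(2S)-but-3-en-2-yl]-3-(2-iodoethyl)-3-methyl-1,2-dioxane | C=C[C@H](C)[C@@H]1CC[C@@](C)(CCI)OO1
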